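**Retrosynthetic overview**
- The strategy rests on the 2,4-disubstituted furan ring: O1, C5 and C4 are the oxygen, CH2 and quaternary carbon of an oxirane, and C3–C2 are the two carbons of an arylalkyne. The O1–C2 bond is made last, by gold-catalysed cycloisomerisation of a 2-alkynyl oxirane that already carries the side-chain carbinol; this furan is the only ring formed in the route.
- The oxirane CH2 (C5) comes from chloromethyllithium added to an α-silyloxy ynone. The ynone comes from a Weinreb amide and a lithium arylacetylide made by Corey–Fuchs homologation of 2,5-dihydroxybenzaldehyde.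
- The single (S)-carbinol stereocentre is bought in methyl (S)-glycidate, which is opened at C3 by an isobutenyl Grignard reagent under copper catalysis; it is never a reaction centre afterwards.
- End game: selective loss of the triethylsilyl ether, Steglich senecioylation, fluoride release of the hydroquinone.

Key step: step 8

Remark on the chemistry: compounds 12 and 13 are formed and used as mixtures of both configurations at the carbon that becomes furan C4, because step 8 makes this carbon sp2.

**Route**

Step 1
Reactants: 1 methyl (2S)-oxirane-2-carboxylate; 2 (2-methylprop-1-en-1-yl)magnesium bromide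
Product: 3 methyl (2S)-2-hydroxy-5-methylhex-4-enoate
Conditions: CuI (10 mol %), THF, −78 → −40 °C; aq. NH4Cl
Reagents that add atoms: none
Why: Copper-catalysed Grignard opening of a terminal epoxide (SN2 at the unsubstituted C3) should outrun addition to the ester at low temperature, and since C2 is not a reaction centre the (S)-configuration of 1 is carried into 3 unchanged.

Step 2
Reactants: 3 methyl (2S)-2-hydroxy-5-methylhex-4-enoate
Product: 4 methyl (2S)-5-methyl-2-(triethylsilyloxy)hex-4-enoate
Conditions: TESCl, imidazole, CH2Cl2, 0 °C → rt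
Reagents that add atoms: chlorotriethylsilane, CC[Si](Cl)(CC)CC
Why: Standard silylation of a secondary alcohol; the triethylsilyl ether tolerates the organolithium steps and can later be removed by mild acid in the presence of aryl silyl ethers.

Step 3
Reactants: 4 methyl (2S)-5-methyl-2-(triethylsilyloxy)hex-4-enoate
Product: 5 (2S)-N-methoxy-N,5-dimethyl-2-(triethylsilyloxy)hex-4-enamide
Conditions: MeNH(OMe)·HCl, i-PrMgCl, THF, −20 → 0 °C
Reagents that add atoms: N,O-dimethylhydroxylamine hydrochloride, CNOC.Cl
Why: Weinreb amide formation by aminolysis of the methyl ester with the chloromagnesium amide made in the flask; this weakly basic amide should not deprotonate the α-carbon, so the stereocentre is kept.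

Step 4
Reactants: 6 2,5-dihydroxybenzaldehyde
Product: 7 2,5-bis(tert-butyldimethylsilyloxy)benzaldehyde
Conditions: TBSCl, imidazole, DMF, rt
Reagents that add atoms: tert-butyldimethylsilyl chloride, CC(C)(C)[Si](C)(C)Cl
Why: Silylation of both phenols removes the acidic protons before the organolithium chemistry and gives ethers that buffered fluoride cleaves at the end.

Step 5
Reactants: 7 2,5-bis(tert-butyldimethylsilyloxy)benzaldehyde
Product: 8 2-(2,2-dibromoethenyl)-1,4-bis(tert-butyldimethylsilyloxy)benzene
Conditions: CBr4, PPh3, Zn dust, CH2Cl2, rt; then 7, rt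
Reagents that add atoms: carbon tetrabromide, BrC(Br)(Br)Br
Why: Ramirez–Corey–Fuchs dibromo-olefination of the aldehyde with the ylide Ph3P=CBr2; generating the ylide with zinc avoids free Ph3PBr2, which could attack the silyl ethers.

Step 6
Reactants: 8 2-(2,2-dibromoethenyl)-1,4-bis(tert-butyldimethylsilyloxy)benzene; 5 (2S)-N-methoxy-N,5-dimethyl-2-(triethylsilyloxy)hex-4-enamide
Product: 11 (4S)-1-[2,5-bis(tert-butyldimethylsilyloxy)phenyl]-7-methyl-4-(triethylsilyloxy)oct-6-en-1-yn-3-one, via lithium arylacetylide 9 (not isolated), via lithium aminal alkoxide 10 (not isolated)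
Conditions: n-BuLi (2 equiv per 8), THF, −78 → 0 °C; then 5, −78 → 0 °C; aq. NH4Cl
Reagents that add atoms: none
Why: The second stage of the Corey–Fuchs reaction (bromine–lithium exchange, Fritsch–Buttenberg–Wiechell rearrangement, metalation) gives the lithium acetylide, which should add only once to the Weinreb amide because the chelated tetrahedral adduct persists until the quench; the acetylide is too weak a base to enolise the amide, so the α-stereocentre is untouched.

Step 7
Reactants: 11 (4S)-1-[2,5-bis(tert-butyldimethylsilyloxy)phenyl]-7-methyl-4-(triethylsilyloxy)oct-6-en-1-yn-3-one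
Product: 13 2-{[2,5-bis(tert-butyldimethylsilyloxy)phenyl]ethynyl}-2-[(1S)-4-methyl-1-(triethylsilyloxy)pent-3-en-1-yl]oxirane (both configurations at the oxirane carbon), via lithium chlorohydrin alkoxide 12 (not isolated)
Conditions: ICH2Cl, MeLi·LiBr, THF, −78 °C; then rt
Reagents that add atoms: chloroiodomethane, ClCI
Why: Iodine–lithium exchange generates chloromethyllithium in the presence of the ketone, the carbenoid should add 1,2 to the ynone carbonyl (carbenoid homologation of a ketone to an epoxide), and on warming the chlorohydrin alkoxide closes by intramolecular Williamson displacement; the new quaternary centre forms as a mixture that step 8 erases.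

Step 8
Reactants: 13 2-{[2,5-bis(tert-butyldimethylsilyloxy)phenyl]ethynyl}-2-[(1S)-4-methyl-1-(triethylsilyloxy)pent-3-en-1-yl]oxirane
Product: 14 triethyl{[(1S)-1-{5-[2,5-bis(tert-butyldimethylsilyloxy)phenyl]furan-3-yl}-4-methylpent-3-en-1-yl]oxy}silane
Conditions: AuCl3 (5 mol %), MeCN, rt
Reagents that add atoms: none
Why: Trivalent gold binds the alkyne as a π-acid and the strained C–O bond at the quaternary propargylic oxirane carbon opens (directly or after reversible capture of the cation by trace water), so that the oxirane oxygen, still bonded to its CH2, adds anti to gold at the aryl-bearing alkyne carbon and forms O1–C2. Loss of a proton from the former oxirane CH2 (or of water) and protodeauration of the C3–Au bond should then give the aromatic furan; the closest known reaction type is the gold-catalysed cycloisomerisation of alkynyl oxiranes to furans. The single ring closes in a 5-endo-dig mode through O, CH2, the quaternary carbon and the two alkyne carbons. No stereocentre is created: the epimeric oxirane carbon becomes sp2 C4 and the neighbouring (S)-carbinol carbon keeps all four of its bonds. The step needs attack at the aryl-bearing carbon by the oxirane oxygen only; the electron-rich aryl group polarises the alkyne toward its own carbon, the bulky silyl ethers on the ortho phenol and on the carbinol are poor nucleophiles that cannot reach a neutral aromatic product without losing silicon, and the alkynophilic catalyst should leave the trisubstituted alkene alone.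

Step 9
Reactants: 14 triethyl{[(1S)-1-{5-[2,5-bis(tert-butyldimethylsilyloxy)phenyl]furan-3-yl}-4-methylpent-3-en-1-yl]oxy}silane
Product: 15 (1S)-1-{5-[2,5-bis(tert-butyldimethylsilyloxy)phenyl]furan-3-yl}-4-methylpent-3-en-1-ol
Conditions: PPTS (cat.), MeOH/CH2Cl2, 0 °C → rt
Reagents that add atoms: none
Why: Mild acid-catalysed methanolysis should cleave the alkyl triethylsilyl ether much faster than the bulkier, less basic aryl tert-butyldimethylsilyl ethers, and only the O–Si bond is broken, so the carbinol keeps its (S)-configuration.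

Step 10
Reactants: 15 (1S)-1-{5-[2,5-bis(tert-butyldimethylsilyloxy)phenyl]furan-3-yl}-4-methylpent-3-en-1-ol; 16 3-methylbut-2-enoic acid
Product: 17 (1S)-1-{5-[2,5-bis(tert-butyldimethylsilyloxy)phenyl]furan-3-yl}-4-methylpent-3-en-1-yl 3-methylbut-2-enoate
Conditions: DCC, DMAP (cat.), CH2Cl2, 0 °C → rt
Reagents that add atoms: none
Why: Steglich esterification acylates the alcohol oxygen without touching the C–O bond at the stereocentre (retention), and it avoids the vinylketene pathway by which senecioyl chloride and amine bases give the deconjugated ester.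

Step 11
Reactants: 17 (1S)-1-{5-[2,5-bis(tert-butyldimethylsilyloxy)phenyl]furan-3-yl}-4-methylpent-3-en-1-yl 3-methylbut-2-enoate
Product: 18 (1S)-1-[5-(2,5-dihydroxyphenyl)furan-3-yl]-4-methylpent-3-en-1-yl 3-methylbut-2-enoate
Conditions: TBAF, AcOH, THF, 0 °C, argon
Reagents that add atoms: none
Why: Fluoride cleaves the two aryl O–Si bonds at 0 °C, and buffering with acetic acid keeps the hydroquinone protonated so that it should neither oxidise to the quinone nor attack the ester.

**Compound list**
1 | methyl (2S)-oxirane-2-carboxylate | COC(=O)[C@@H]1CO1 | starting material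
2 | (2-methylprop-1-en-1-yl)magnesium bromide | CC(C)=C[Mg]Br | starting material
3 | methyl (2S)-2-hydroxy-5-methylhex-4-enoate | CC(C)=CC[C@H](O)C(=O)OC | intermediate
4 | methyl (2S)-5-methyl-2-(triethylsilyloxy)hex-4-enoate | CC(C)=CC[C@H](O[Si](CC)(CC)CC)C(=O)OC | intermediate
5 | (2S)-N-methoxy-N,5-dimethyl-2-(triethylsilyloxy)hex-4-enamide | CC(C)=CC[C@H](O[Si](CC)(CC)CC)C(=O)N(C)OC | intermediate
6 | 2,5-dihydroxybenzaldehyde | O=Cc1cc(O)ccc1O | starting material
7 | 2,5-bis(tert-butyldimethylsilyloxy)benzaldehyde | O=Cc1cc(O[Si](C)(C)C(C)(C)C)ccc1O[Si](C)(C)C(C)(C)C | intermediate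
8 | 2-(2,2-dibromoethenyl)-1,4-bis(tert-butyldimethylsilyloxy)benzene | BrC(Br)=Cc1cc(O[Si](C)(C)C(C)(C)C)ccc1O[Si](C)(C)C(C)(C)C | intermediate
9 | lithium [2,5-bis(tert-butyldimethylsilyloxy)phenyl]acetylide (not isolated) | [Li]C#Cc1cc(O[Si](C)(C)C(C)(C)C)ccc1O[Si](C)(C)C(C)(C)C | intermediate
10 | lithium (4S)-1-[2,5-bis(tert-butyldimethylsilyloxy)phenyl]-3-[methoxy(methyl)amino]-7-methyl-4-(triethylsilyloxy)oct-6-en-1-yn-3-olate, mixture at C3 (not isolated) | CC(C)=CC[C@H](O[Si](CC)(CC)CC)C(O[Li])(N(C)OC)C#Cc1cc(O[Si](C)(C)C(C)(C)C)ccc1O[Si](C)(C)C(C)(C)C | intermediate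
11 | (4S)-1-[2,5-bis(tert-butyldimethylsilyloxy)phenyl]-7-methyl-4-(triethylsilyloxy)oct-6-en-1-yn-3-one | CC(C)=CC[C@H](O[Si](CC)(CC)CC)C(=O)C#Cc1cc(O[Si](C)(C)C(C)(C)C)ccc1O[Si](C)(C)C(C)(C)C | intermediate
12 | lithium (4S)-1-[2,5-bis(tert-butyldimethylsilyloxy)phenyl]-3-(chloromethyl)-7-methyl-4-(triethylsilyloxy)oct-6-en-1-yn-3-olate, mixture at C3 (not isolated) | CC(C)=CC[C@H](O[Si](CC)(CC)CC)C(CCl)(O[Li])C#Cc1cc(O[Si](C)(C)C(C)(C)C)ccc1O[Si](C)(C)C(C)(C)C | intermediate
13 | 2-{[2,5-bis(tert-butyldimethylsilyloxy)phenyl]ethynyl}-2-[(1S)-4-methyl-1-(triethylsilyloxy)pent-3-en-1-yl]oxirane, mixture at the oxirane carbon | CC(C)=CC[C@H](O[Si](CC)(CC)CC)C1(CO1)C#Cc1cc(O[Si](C)(C)C(C)(C)C)ccc1O[Si](C)(C)C(C)(C)C | intermediate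
14 | triethyl{[(1S)-1-{5-[2,5-bis(tert-butyldimethylsilyloxy)phenyl]furan-3-yl}-4-methylpent-3-en-1-yl]oxy}silane | CC(C)=CC[C@H](O[Si](CC)(CC)CC)c1coc(-c2cc(O[Si](C)(C)C(C)(C)C)ccc2O[Si](C)(C)C(C)(C)C)c1 | intermediate
15 | (1S)-1-{5-[2,5-bis(tert-butyldimethylsilyloxy)phenyl]furan-3-yl}-4-methylpent-3-en-1-ol | CC(C)=CC[C@H](O)c1coc(-c2cc(O[Si](C)(C)C(C)(C)C)ccc2O[Si](C)(C)C(C)(C)C)c1 | intermediate
16 | 3-methylbut-2-enoic acid | CC(C)=CC(=O)O | starting material
17 | (1S)-1-{5-[2,5-bis(tert-butyldimethylsilyloxy)phenyl]furan-3-yl}-4-methylpent-3-en-1-yl 3-methylbut-2-enoate | CC(C)=CC[C@H](OC(=O)C=C(C)C)c1coc(-c2cc(O[Si](C)(C)C(C)(C)C)ccc2O[Si](C)(C)C(C)(C)C)c1 | intermediate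
18 | (1S)-1-[5-(2,5-dihydroxyphenyl)furan-3-yl]-4-methylpent-3-en-1-yl 3-methylbut-2-enoate | CC(C)=CC[C@H](OC(=O)C=C(C)C)c1coc(-c2cc(O)ccc2O)c1 | target

**Totals**
Total step count: 11. Longest linear sequence: 9 steps (steps 1, 2, 3, 6, 7, 8, 9, 10, 11).

**Steps most likely to fail**

Step 8 (key step). The cyclisation may be diverted in three ways:
- attack of the ortho silyloxy oxygen on the activated alkyne, closing a benzofuran with loss of silicon;
- a 1,2-shift to the cationic quaternary carbon after the oxirane opens (Meinwald-type rearrangement); a hydride shift from the carbinol carbon would also erase the stereocentre;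
- acid-induced loss of the triethylsilyl group before ring closure.

The fallback sets out from ynone 11 and avoids the oxirane. LiCH2OLi (from Bu3SnCH2OH and two equivalents of n-BuLi, THF, −78 °C) should add to the ketone carbonyl to give the 3-alkyne-1,2-diol (3S)-2-{[2,5-bis(tert-butyldimethylsilyloxy)phenyl]ethynyl}-6-methyl-3-(triethylsilyloxy)hept-5-ene-1,2-diol F1 as a mixture at C2. Stirring F1 with AgNO3 on silica gel (CH2Cl2, rt, dark) should then bring about 5-endo-dig addition of the primary hydroxyl to the aryl-bearing alkyne carbon and loss of water from the tertiary carbinol, which returns the route at furan 14. In this variant the ring oxygen is a free hydroxyl from the start and no cation is generated at the quaternary carbon.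

Step 7. The organolithium may enolise the α-silyloxy ynone (erosion of the stereocentre) or add in conjugate fashion, or the carbenoid may decompose before it adds. The fallback reverses the order of the two carbon–carbon bond formations and sets out from Weinreb amide 5. Chloromethyllithium (ICH2Cl, MeLi·LiBr, THF, −78 °C) should stop at the α-chloroketone (3S)-1-chloro-6-methyl-3-(triethylsilyloxy)hept-5-en-2-one F2. Acetylide 9 (from 8 and n-BuLi as in step 6), added to F2 at −78 °C, should give the same chlorohydrin alkoxide 12, which closes on warming and returns the route at oxirane 13.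

Step 9. The acid may ionise the furan-3-yl carbinol through its oxygen-stabilised cation (racemisation or methyl ether formation) or begin to cleave an aryl silyl ether. The fallback sets out from 14 and uses no acid. TBAF/AcOH (THF, 0 °C) should remove all three silyl groups to give the triol 2-{4-[(1S)-1-hydroxy-4-methylpent-3-en-1-yl]furan-2-yl}benzene-1,4-diol F3. TBSCl (2 equivalents) and imidazole (CH2Cl2, 0 °C) should then silylate the two phenols, which react far faster than the secondary alcohol, and return the route at 15.

**Further compounds**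
F1 | step 8 | (3S)-2-{[2,5-bis(tert-butyldimethylsilyloxy)phenyl]ethynyl}-6-methyl-3-(triethylsilyloxy)hept-5-ene-1,2-diol (mixture at C2) | CC(C)=CC[C@H](O[Si](CC)(CC)CC)C(O)(CO)C#Cc1cc(O[Si](C)(C)C(C)(C)C)ccc1O[Si](C)(C)C(C)(C)C
F2 | step 7 | (3S)-1-chloro-6-methyl-3-(triethylsilyloxy)hept-5-en-2-one | CC(C)=CC[C@H](O[Si](CC)(CC)CC)C(=O)CCl
F3 | step 9 | 2-{4-[(1S)-1-hydroxy-4-methylpent-3-en-1-yl]furan-2-yl}benzene-1,4-diol | CC(C)=CC[C@H](O)c1coc(-c2cc(O)ccc2O)c1
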